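Ring A of the flavone is made last. Because C7 and C8 are unsubstituted CH positions while C5 and C6 both carry oxygen, ring A is disconnected across C7–C8 and C5–C6. That leaves a preformed ring C: a 6-aryl-4-pyranone whose C-methyl becomes C8 and whose ester carbon becomes C5, plus a two-carbon dimethoxyacrylate that supplies C6 (with its methoxy group) and C7. In one operation a Michael–Dieckmann benzannulation forges both bonds, closes ring A as a C6-blocked cyclohexadienone and places both oxygens correctly; loss of the C6 ester then aromatises ring A and a final O-methylation gives the target.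

Key step: step 6

Remark on the chemistry: flavone numbering (O1, C2 to C8a) is used for ring A and ring C atoms of all intermediates. The only stereocentre on the route (C6 of 17 and 18) is formed as a racemate and disappears in step 7, so the achiral target needs no stereocontrol. Either geometric isomer of 14 would serve, because both alkene carbons are rebuilt in step 6.

Step 1
Reactants: 1 1,2,4,5-tetramethoxybenzene
Product: 3 3-iodo-1,2,4,5-tetramethoxybenzene, via aryllithium 2 (not isolated)
Conditions: n-BuLi, THF, 0 °C → rt; then I2, THF, −78 °C → rt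
Reagents that add atoms: iodine, [I][I]
Why: Directed ortho-metalation: the two ring C–H bonds of 1 are equivalent and each is flanked by two methoxy groups, so n-BuLi should give a single aryllithium that iodine traps by iodinolysis.

Step 2
Reactants: 3 3-iodo-1,2,4,5-tetramethoxybenzene; 4 propiolic acid
Product: 5 3-(2,3,5,6-tetramethoxyphenyl)prop-2-ynoic acid
Conditions: PdCl2(PPh3)2 (cat.), 1,4-bis(diphenylphosphino)butane (cat.), DBU, DMSO, 40 °C; aq. HCl work-up
Reagents that add atoms: none
Why: Copper-free Sonogashira coupling of the amidinium propiolate after oxidative addition of the aryl iodide to zerovalent palladium, run at low temperature so that neither propiolic acid nor the product should decarboxylate.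

Step 3
Reactants: 5 3-(2,3,5,6-tetramethoxyphenyl)prop-2-ynoic acid
Product: 6 3-(2,3,5,6-tetramethoxyphenyl)prop-2-ynoyl chloride
Conditions: (COCl)2, DMF (cat.), CH2Cl2, 0 °C → rt; evaporate, use crude
Reagents that add atoms: oxalyl chloride, O=C(Cl)C(=O)Cl
Why: Standard acid chloride formation through the chloroiminium (Vilsmeier-type) species generated from catalytic DMF, kept at or below room temperature so that the electron-rich arylalkyne is left untouched.

Step 4
Reactants: 6 3-(2,3,5,6-tetramethoxyphenyl)prop-2-ynoyl chloride; 7 methyl acetoacetate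
Product: 10 methyl 2-methyl-4-oxo-6-(2,3,5,6-tetramethoxyphenyl)-4H-pyran-3-carboxylate, via chloromagnesium enolate 8 (not isolated), via enolised alkynoyl tricarbonyl 9 (not isolated)
Conditions: MgCl2, pyridine, CH2Cl2, 0 °C; then 6, 0 °C → rt; then DMAP (cat.), rt
Reagents that add atoms: none
Why: Soft-enolisation C-acylation of a β-keto ester (the chelated magnesium enolate reacts at carbon, not oxygen) gives the enolised tricarbonyl 9, whose acetyl enol oxygen should then close onto the aryl-bearing alkyne carbon by 6-endo-dig oxa-Michael addition under nucleophilic amine catalysis, placing the methyl at C2 and the ester at C3 of the 4-pyranone.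

Step 5
Reactants: 11 methyl methoxyacetate; 12 methyl formate
Product: 14 methyl (Z)-2,3-dimethoxyprop-2-enoate, via sodium formyl enolate 13 (not isolated)
Conditions: NaH, THF, 0 °C → rt; then Me2SO4, DMF, rt
Reagents that add atoms: dimethyl sulfate, COS(=O)(=O)OC
Why: Crossed Claisen formylation of the ester enolate by non-enolisable methyl formate gives the formyl ester enolate, which the hard electrophile dimethyl sulfate should alkylate on oxygen to the β-methoxyacrylate, expected as the isomer with the β-methoxy group trans to the ester, that is (Z).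

Step 6
Reactants: 10 methyl 2-methyl-4-oxo-6-(2,3,5,6-tetramethoxyphenyl)-4H-pyran-3-carboxylate; 14 methyl (Z)-2,3-dimethoxyprop-2-enoate
Product: 18 methyl 6-methoxy-4,5-dioxo-2-(2,3,5,6-tetramethoxyphenyl)-5,6-dihydro-4H-chromene-6-carboxylate (racemic), via lithium dienolate 15 (not isolated), via Michael adduct enolate 16 (not isolated), via ring-closed methoxy ketone 17 (not isolated)
Conditions: LiN(iPr)2 (1.05 equiv), THF, −78 °C; then 14, −78 → −20 °C; AcOH, −78 °C
Reagents that add atoms: none
Why: Proposed new method: the C-methyl of 10 is vinylogously acidified by both the ring ketone and the C3 ester, so LiN(iPr)2 should give the exocyclic dienolate 15, which, like an ortho-toluate anion, adds through its CH2 carbon to the β-carbon of 14 (C7–C8 bond), the closest known reaction type being the Staunton–Weinreb annulation of toluate anions with β-methoxy enones and enoates, extended here to a 2-methyl-4-pyranone-3-carboxylate donor and an α-methoxylated acceptor. The ester enolate 16 then attacks the adjacent pyranone ester in a 6-exo-trig Dieckmann closure (C5–C6 bond, ring A) to give 17, and the liberated LiOMe removes a doubly activated C8 proton so that the C7 methoxide leaves by E1cB and the C7=C8 alkene of 18 results. If methoxide instead leaves 16 before ring closure, the enoate formed is deprotonated again at C8 and its dienolate closes through the same α-carbon, so both orders of events converge on 18. C6 becomes a quaternary stereocentre with no controlling element and is formed as a racemate, which is acceptable because step 7 erases it. The step needs attack through the exocyclic carbon and not through ring carbon C3 (secured by retention of the pyranone conjugation), conjugate and not carbonyl addition to 14 (secured by the poorly electrophilic, α-oxygenated ester), and no free amide base that could metalate 14 (secured by using barely more than one equivalent of base). Loss of the C6 ester through attack of methoxide on warming would only anticipate step 7, since it leads to 19.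

Step 7
Reactants: 18 methyl 6-methoxy-4,5-dioxo-2-(2,3,5,6-tetramethoxyphenyl)-5,6-dihydro-4H-chromene-6-carboxylate (racemic)
Product: 19 5-hydroxy-6-methoxy-2-(2,3,5,6-tetramethoxyphenyl)-4H-chromen-4-one
Conditions: LiCl, DMSO, H2O (2 equiv), 100 °C
Reagents that add atoms: none
Why: Krapcho dealkoxycarbonylation: chloride removes the ester methyl by SN2, the β-keto carboxylate loses CO2, and the resulting C5 enolate is the phenoxide of aromatic ring A, so aromatisation drives the reaction and erases the C6 stereocentre while the methyl ethers should stay intact.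

Step 8
Reactants: 19 5-hydroxy-6-methoxy-2-(2,3,5,6-tetramethoxyphenyl)-4H-chromen-4-one
Product: 20 5,6,2',3',5',6'-hexamethoxyflavone
Conditions: Me2SO4, K2CO3, acetone, reflux
Reagents that add atoms: dimethyl sulfate, COS(=O)(=O)OC
Why: Williamson O-methylation of the hydrogen-bonded 5-hydroxyl, slow but dependable for 5-hydroxyflavones with excess dimethyl sulfate and carbonate at reflux.

Compound list
1 | 1,2,4,5-tetramethoxybenzene | COc1cc(OC)c(OC)cc1OC | starting material
2 | (2,3,5,6-tetramethoxyphenyl)lithium (formed in the flask, not isolated) | [Li]c1c(OC)c(OC)cc(OC)c1OC | intermediate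
3 | 3-iodo-1,2,4,5-tetramethoxybenzene | Ic1c(OC)c(OC)cc(OC)c1OC | intermediate
4 | propiolic acid (prop-2-ynoic acid) | C#CC(=O)O | starting material
5 | 3-(2,3,5,6-tetramethoxyphenyl)prop-2-ynoic acid | COc1cc(OC)c(OC)c(C#CC(=O)O)c1OC | intermediate
6 | 3-(2,3,5,6-tetramethoxyphenyl)prop-2-ynoyl chloride | COc1cc(OC)c(OC)c(C#CC(=O)Cl)c1OC | intermediate
7 | methyl acetoacetate (methyl 3-oxobutanoate) | CC(=O)CC(=O)OC | starting material
8 | chloromagnesium enolate of methyl acetoacetate (formed in the flask, not isolated) | COC(=O)C=C(C)O[Mg]Cl | intermediate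
9 | methyl 2-acetyl-3-oxo-5-(2,3,5,6-tetramethoxyphenyl)pent-4-ynoate, drawn as its acetyl enol (formed in the flask, not isolated) | COC(=O)C(C(=O)C#Cc1c(OC)c(OC)cc(OC)c1OC)=C(C)O | intermediate
10 | methyl 2-methyl-4-oxo-6-(2,3,5,6-tetramethoxyphenyl)-4H-pyran-3-carboxylate | COC(=O)c1c(C)oc(-c2c(OC)c(OC)cc(OC)c2OC)cc1=O | intermediate
11 | methyl methoxyacetate | COCC(=O)OC | starting material
12 | methyl formate | COC=O | starting material
13 | sodium enolate of methyl 2-methoxy-3-oxopropanoate, geometry mobile (formed in the flask, not isolated) | [Na+].[O-]C=C(OC)C(=O)OC | intermediate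
14 | methyl (Z)-2,3-dimethoxyprop-2-enoate | CO/C=C(\OC)C(=O)OC | intermediate
15 | lithium dienolate of 10, deprotonated at the C-methyl (formed in the flask, not isolated) | [Li+].[CH2-]c1oc(-c2c(OC)c(OC)cc(OC)c2OC)cc(=O)c1C(=O)OC | intermediate
16 | lithium ester enolate of methyl 4-oxo-6-(2,3,5,6-tetramethoxyphenyl)-2-(2,3,4-trimethoxy-4-oxobutyl)-4H-pyran-3-carboxylate, racemic (formed in the flask, not isolated) | [Li+].COC([O-])=C(OC)C(OC)Cc1oc(-c2c(OC)c(OC)cc(OC)c2OC)cc(=O)c1C(=O)OC | intermediate
17 | methyl 6,7-dimethoxy-4,5-dioxo-2-(2,3,5,6-tetramethoxyphenyl)-5,6,7,8-tetrahydro-4H-chromene-6-carboxylate, racemic mixture of diastereomers (formed in the flask, not isolated) | COC(=O)C1(OC)C(OC)Cc2oc(-c3c(OC)c(OC)cc(OC)c3OC)cc(=O)c2C1=O | intermediate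
18 | methyl 6-methoxy-4,5-dioxo-2-(2,3,5,6-tetramethoxyphenyl)-5,6-dihydro-4H-chromene-6-carboxylate, racemic at C6 | COC(=O)C1(OC)C=Cc2oc(-c3c(OC)c(OC)cc(OC)c3OC)cc(=O)c2C1=O | intermediate
19 | 5-hydroxy-6-methoxy-2-(2,3,5,6-tetramethoxyphenyl)-4H-chromen-4-one | COc1ccc2oc(-c3c(OC)c(OC)cc(OC)c3OC)cc(=O)c2c1O | intermediate
20 | 5,6,2',3',5',6'-hexamethoxyflavone, that is 5,6-dimethoxy-2-(2,3,5,6-tetramethoxyphenyl)-4H-chromen-4-one | COc1cc(OC)c(OC)c(-c2cc(=O)c3c(OC)c(OC)ccc3o2)c1OC | target

Total step count: 8. Longest linear sequence: 7 (steps 1, 2, 3, 4, 6, 7, 8); step 5 is a one-step side branch.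

Steps most likely to fail

Step 6. The stabilised dienolate may fail to add to the electron-rich, α-oxygenated acrylate, or add slowly and reversibly. On warming, proton transfer to the acrylate or attack of the dienolate on C2 of unreacted pyranone could then take over. The fallback gives up the late construction of ring A and uses classical flavone chemistry; it sets out from aryllithium 2 (made from 1 as in step 1) and comes back to the route at the target 20.
- Quenching 2 with DMF should give 2,3,5,6-tetramethoxybenzaldehyde F1.
- Ring A is taken from commercial 1-(2-hydroxy-6-methoxyphenyl)ethanone. Elbs persulfate oxidation (K2S2O8, aq. NaOH, rt) hydroxylates it para to the phenol by way of potassium 3-acetyl-4-hydroxy-2-methoxyphenyl sulfate F2. Hot dilute HCl cleaves F2 to 1-(3,6-dihydroxy-2-methoxyphenyl)ethanone F3.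
- The free, non-chelated hydroxyl of F3 is methylated (Me2SO4, one equivalent, K2CO3, acetone) to 1-(6-hydroxy-2,3-dimethoxyphenyl)ethanone F4.
- Claisen–Schmidt condensation of F4 with F1 (KOH, EtOH, rt) should give (E)-1-(6-hydroxy-2,3-dimethoxyphenyl)-3-(2,3,5,6-tetramethoxyphenyl)prop-2-en-1-one F5.
- Oxidative cyclisation of F5 (I2 cat., DMSO, 120 °C) closes ring C and delivers 20.

Step 4. Closure of the enol onto the alkyne may be slowed by the doubly ortho-substituted aryl group, so that 5-exo closure at the inner alkyne carbon, or amine addition to the alkynoyl chloride before C-acylation, competes. The fallback avoids the alkyne and closes the pyranone by dehydrative addition–elimination at an unhindered enamine carbon; it sets out from 2 and from 7 and comes back at 10, so the iodination and steps 2 and 3 are no longer needed.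
- Quenching 2 with CO2 gives 2,3,5,6-tetramethoxybenzoic acid F6, which (COCl)2 with catalytic DMF converts into 2,3,5,6-tetramethoxybenzoyl chloride F7.
- Condensation of 7 with N,N-dimethylacetamide dimethyl acetal (toluene, 80 °C) gives methyl 2-acetyl-3-(dimethylamino)but-2-enoate F8.
- Deprotonation of F8 with LiN(SiMe3)2 (2 equiv, THF, −78 °C) forms the lithium enolate of its acetyl group F9.
- F7 acylates F9 at carbon to give methyl 2-[1-(dimethylamino)ethylidene]-3,5-dioxo-5-(2,3,5,6-tetramethoxyphenyl)pentanoate F10.
- Aqueous HCl then lets the enol oxygen of the aryl ketone displace dimethylamine from the enamine carbon, closing F10 to 10.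

Step 2. Oxidative addition at the hindered, electron-rich iodide may be slow enough to demand heating, and heating brings decarboxylation of the propiolate and a second coupling of the freed alkyne. The fallback separates the coupling from the carboxyl group; it sets out from 3 and comes back at 5.
- Sonogashira coupling of 3 with ethynyltrimethylsilane (PdCl2(PPh3)2, CuI, Et3N, 60 °C) gives trimethyl[(2,3,5,6-tetramethoxyphenyl)ethynyl]silane F11.
- K2CO3 in MeOH removes the silyl group to give 3-ethynyl-1,2,4,5-tetramethoxybenzene F12.
- n-BuLi (1 equiv, THF, −78 °C) forms lithium (2,3,5,6-tetramethoxyphenyl)acetylide F13, which is carboxylated with CO2 and acidified to 5.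

Further compounds
F1 | step 6 | 2,3,5,6-tetramethoxybenzaldehyde | COc1cc(OC)c(OC)c(C=O)c1OC
F2 | step 6 | potassium 3-acetyl-4-hydroxy-2-methoxyphenyl sulfate | [K+].CC(=O)c1c(O)ccc(OS(=O)(=O)[O-])c1OC
F3 | step 6 | 1-(3,6-dihydroxy-2-methoxyphenyl)ethanone | CC(=O)c1c(O)ccc(O)c1OC
F4 | step 6 | 1-(6-hydroxy-2,3-dimethoxyphenyl)ethanone | CC(=O)c1c(O)ccc(OC)c1OC
F5 | step 6 | (E)-1-(6-hydroxy-2,3-dimethoxyphenyl)-3-(2,3,5,6-tetramethoxyphenyl)prop-2-en-1-one | COc1cc(OC)c(OC)c(/C=C/C(=O)c2c(O)ccc(OC)c2OC)c1OC
F6 | step 4 | 2,3,5,6-tetramethoxybenzoic acid | COc1cc(OC)c(OC)c(C(=O)O)c1OC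
F7 | step 4 | 2,3,5,6-tetramethoxybenzoyl chloride | COc1cc(OC)c(OC)c(C(=O)Cl)c1OC
F8 | step 4 | methyl 2-acetyl-3-(dimethylamino)but-2-enoate | COC(=O)C(C(C)=O)=C(C)N(C)C
F9 | step 4 | lithium enolate of F8, deprotonated at the acetyl methyl | [Li+].C=C([O-])C(C(=O)OC)=C(C)N(C)C
F10 | step 4 | methyl 2-[1-(dimethylamino)ethylidene]-3,5-dioxo-5-(2,3,5,6-tetramethoxyphenyl)pentanoate | COC(=O)C(=C(C)N(C)C)C(=O)CC(=O)c1c(OC)c(OC)cc(OC)c1OC
F11 | step 2 | trimethyl[(2,3,5,6-tetramethoxyphenyl)ethynyl]silane | COc1cc(OC)c(OC)c(C#C[Si](C)(C)C)c1OC
F12 | step 2 | 3-ethynyl-1,2,4,5-tetramethoxybenzene | COc1cc(OC)c(OC)c(C#C)c1OC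
F13 | step 2 | lithium (2,3,5,6-tetramethoxyphenyl)acetylide | [Li]C#Cc1c(OC)c(OC)cc(OC)c1OC
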